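**Retrosynthetic overview**

1. Target ⇒ acylation of O4, anti-selective reduction of a C4 ketone directed by the C3 hydroxyl, and angeloylation of O1; both esters go on last, each when only one secondary OH is free.
2. cis-1,3-Diol (C1–OH and the tertiary isopropyl carbinol C3) ⇒ cyclopentenone by Luche reduction, OH-directed epoxidation and hydride opening; the C4 ketone is masked as a dioxolane meanwhile.
3. β,γ-Unsaturated seven-membered ketone ⇒ 1,6-reduction of a cycloheptadienone.
4. Key disconnection: cycloheptadienone ⇒ α-methyl α-diazoketone by intramolecular Büchner reaction (arene cyclopropanation, 6π ring opening). The five- and seven-membered rings form together and the angular methyl centre is set; the arene supplies the C4 oxygen (as OMe) and the C6 methyl.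
5. Diazoketone ⇒ arylboronic acid 1 + enoate 2 by asymmetric conjugate arylation, the only external source of chirality.

Assumption: the stereodescriptors of the given SMILES are taken literally (cis-fused core, (1S,3S,3aR,4R,8aR) in azulene numbering); azulene numbering is used for all bicyclic compounds (C1 bears the angelate, C3 the isopropyl carbinol, C4 the benzoate, C3a/C8a are the ring-fusion carbons).

**Route**

Step 1
Reactants: 1 (2-methoxy-4-methylphenyl)boronic acid; 2 ethyl (2E)-4-methylpent-2-enoate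
Product: 3 ethyl (3S)-3-(2-methoxy-4-methylphenyl)-4-methylpentanoate
Conditions: [Rh(acac)(C2H4)2] (3 mol %), (S)-BINAP (3.3 mol %), dioxane/H2O 10:1, 100 °C
Reagents that add atoms: none
Why: Hayashi–Miyaura rhodium-catalysed asymmetric 1,4-addition, in which the aryl–rhodium–BINAP species carbometalates one enantioface of the (E)-enoate; the (S)-ligand is chosen because it should give the 3S benzylic centre with a β-isopropyl acceptor.

Step 2
Reactants: 3 ethyl (3S)-3-(2-methoxy-4-methylphenyl)-4-methylpentanoate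
Product: 4 (3S)-3-(2-methoxy-4-methylphenyl)-4-methylpentanoic acid
Conditions: LiOH, THF/MeOH/H2O 3:1:1, 23 °C; then 1 M HCl
Reagents that add atoms: lithium hydroxide, [Li+].[OH-]
Why: Ester saponification; the stereocentre is β to the carbonyl and cannot epimerise.

Step 3
Reactants: 4 (3S)-3-(2-methoxy-4-methylphenyl)-4-methylpentanoic acid
Product: 6 (5S)-2-diazo-5-(2-methoxy-4-methylphenyl)-6-methylheptan-3-one, via acid chloride 5 (not isolated)
Conditions: (COCl)2, DMF (cat.), CH2Cl2, 0 to 23 °C, evaporate; then CH3CHN2 (3 equiv), Et2O, −20 to 0 °C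
Reagents that add atoms: diazoethane, CC=[N+]=[N-]
Why: Arndt–Eistert-type acylation of diazoethane by the acid chloride (a second equivalent of diazoethane takes up the HCl) gives the α-methyl α-diazoketone regiochemically unambiguously and leaves the stereocentre untouched.

Step 4
Reactants: 6 (5S)-2-diazo-5-(2-methoxy-4-methylphenyl)-6-methylheptan-3-one
Product: 9 (3S,3aR,8aR)-6,8a-dimethyl-3-(propan-2-yl)-2,3,3a,8a-tetrahydroazulene-1,4-dione, via norcaradiene 7 (not isolated), via methoxyazulenone 8 (not isolated)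
Conditions: Rh2(OAc)4 (1 mol %), CH2Cl2, 40 °C, slow addition of 6; then 0.5 M aq. oxalic acid, THF, 0 °C
Reagents that add atoms: water, O
Why: Intramolecular Büchner reaction, in which rhodium-catalysed carbene transfer from 6 cyclopropanates the ipso/ortho bond on the unsubstituted side of the arene and norcaradiene 7 opens by 6π electrocyclisation to cycloheptatriene 8, so both carbocycles form at once; the benzylic centre (its H eclipsing the methoxy-bearing ortho carbon, isopropyl turned away from the incoming carbene) should place the new angular methyl trans to isopropyl, and the mild acid then hydrolyses the methyl enol ether with protonation of C3a anti to isopropyl to give the cis-fused dienone.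

Step 5
Reactants: 9 (3S,3aR,8aR)-6,8a-dimethyl-3-(propan-2-yl)-2,3,3a,8a-tetrahydroazulene-1,4-dione
Product: 11 (3S,3aR,8aR)-6,8a-dimethyl-3-(propan-2-yl)-2,3,3a,5,8,8a-hexahydroazulene-1,4-dione, via lithium dienolate 10 (not isolated)
Conditions: Li (2.2 equiv), NH3(l)/THF, t-BuOH (1 equiv), −78 °C; then solid NH4Cl
Reagents that add atoms: none
Why: Dissolving-metal 1,6-reduction of the linear dienone puts H on C8, and kinetic α-protonation (C5) of dienolate 10 on quench leaves the C6=C7 alkene out of conjugation, while the isolated C1 ketone is reduced much more slowly with only 2.2 equivalents of lithium.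

Step 6
Reactants: 11 (3S,3aR,8aR)-6,8a-dimethyl-3-(propan-2-yl)-2,3,3a,5,8,8a-hexahydroazulene-1,4-dione
Product: 12 (3S,3aR,8aR)-4,4-(ethane-1,2-diyldioxy)-6,8a-dimethyl-3-(propan-2-yl)-2,3,3a,4,5,8-hexahydroazulen-1(8aH)-one
Conditions: Me3SiOCH2CH2OSiMe3 (1.2 equiv), Me3SiOSO2CF3 (5 mol %), CH2Cl2, −78 to −40 °C
Reagents that add atoms: 1,2-bis(trimethylsilyloxy)ethane, C[Si](C)(C)OCCO[Si](C)(C)C
Why: Noyori ketalisation is expected to take the cycloheptanone carbonyl (C4) in preference to the cyclopentanone carbonyl flanked by the quaternary carbon, and the aprotic low-temperature conditions neither move the alkene into conjugation nor epimerise C3a.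

Step 7
Reactants: 12 (3S,3aR,8aR)-4,4-(ethane-1,2-diyldioxy)-6,8a-dimethyl-3-(propan-2-yl)-2,3,3a,4,5,8-hexahydroazulen-1(8aH)-one
Product: 14 (3aR,8aR)-4,4-(ethane-1,2-diyldioxy)-6,8a-dimethyl-3-(propan-2-yl)-3a,4,5,8-tetrahydroazulen-1(8aH)-one, via lithium enolate 13 (not isolated)
Conditions: LiN(iPr)2, THF, −78 °C; then PhS(Cl)=N-t-Bu, −78 °C
Reagents that add atoms: none
Why: Mukaiyama dehydrogenation, in which the C1 ketone can enolise only toward C2 and enolate 13 is sulfenylated and loses the sulfenamide by syn-elimination together with the C3 hydrogen, giving the enone and erasing the now superfluous C3 stereocentre.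

Step 8
Reactants: 14 (3aR,8aR)-4,4-(ethane-1,2-diyldioxy)-6,8a-dimethyl-3-(propan-2-yl)-3a,4,5,8-tetrahydroazulen-1(8aH)-one
Product: 15 (1S,3aR,8aR)-4,4-(ethane-1,2-diyldioxy)-6,8a-dimethyl-3-(propan-2-yl)-1,3a,4,5,8,8a-hexahydroazulen-1-ol
Conditions: NaBH4, CeCl3·7H2O, MeOH, −78 °C
Reagents that add atoms: none
Why: Luche 1,2-reduction, in which hydride should add to the C1 carbonyl from the convex face of the cis-fused bicycle (the face of the angular methyl, away from the seven-membered ring and its dioxolane), giving the 1S alcohol with OH trans to that methyl.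

Step 9
Reactants: 15 (1S,3aR,8aR)-4,4-(ethane-1,2-diyldioxy)-6,8a-dimethyl-3-(propan-2-yl)-1,3a,4,5,8,8a-hexahydroazulen-1-ol
Product: 16 (1R,2R,3S,3aS,8aR)-2,3-epoxy-4,4-(ethane-1,2-diyldioxy)-6,8a-dimethyl-3-(propan-2-yl)-1,2,3,3a,4,5,8,8a-octahydroazulen-1-ol
Conditions: VO(acac)2 (5 mol %), t-BuOOH, CH2Cl2, 0 °C
Reagents that add atoms: tert-butyl hydroperoxide, CC(C)(C)OO
Why: Sharpless-type vanadium-catalysed hydroxyl-directed epoxidation delivers oxygen to the C2=C3 face syn to the allylic OH (so the future C3–O bond is trans to the angular methyl), while the isolated C6=C7 alkene has no directing group and stays intact.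

Step 10
Reactants: 16 (1R,2R,3S,3aS,8aR)-2,3-epoxy-4,4-(ethane-1,2-diyldioxy)-6,8a-dimethyl-3-(propan-2-yl)-1,2,3,3a,4,5,8,8a-octahydroazulen-1-ol
Product: 17 (1S,3S,3aS,8aR)-4,4-(ethane-1,2-diyldioxy)-6,8a-dimethyl-3-(propan-2-yl)-1,2,3,3a,4,5,8,8a-octahydroazulene-1,3-diol
Conditions: NaAlH2(OCH2CH2OCH3)2, THF, 0 to 23 °C
Reagents that add atoms: none
Why: Regioselective hydride opening of a 2,3-epoxy alcohol, in which the O1-bound aluminate delivers hydride by SN2 attack to the adjacent, less substituted epoxide carbon C2 and leaves the tertiary C3–O bond in place, giving the cis-1,3-diol with isopropyl on the convex face.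

Step 11
Reactants: 17 (1S,3S,3aS,8aR)-4,4-(ethane-1,2-diyldioxy)-6,8a-dimethyl-3-(propan-2-yl)-1,2,3,3a,4,5,8,8a-octahydroazulene-1,3-diol; 18 (2Z)-2-methylbut-2-enoic anhydride (angelic anhydride)
Product: 20 (1S,3S,3aS,8aR)-4,4-(ethane-1,2-diyldioxy)-3-hydroxy-6,8a-dimethyl-3-(propan-2-yl)-1,2,3,3a,4,5,8,8a-octahydroazulen-1-yl (2Z)-2-methylbut-2-enoate, via lithium alkoxide 19 (not isolated)
Conditions: LiN(SiMe3)2 (1.05 equiv), THF, −78 °C; then 18, −78 to 0 °C; aq. NH4Cl
Reagents that add atoms: none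
Why: O-acylation of the lithium alkoxide of the only secondary hydroxyl by the anhydride, conditions used to angeloylate hindered alcohols without Z to E isomerisation, the tertiary hydroxyl being too hindered to react.

Step 12
Reactants: 20 (1S,3S,3aS,8aR)-4,4-(ethane-1,2-diyldioxy)-3-hydroxy-6,8a-dimethyl-3-(propan-2-yl)-1,2,3,3a,4,5,8,8a-octahydroazulen-1-yl (2Z)-2-methylbut-2-enoate
Product: 21 (1S,3S,3aS,8aR)-3-hydroxy-6,8a-dimethyl-4-oxo-3-(propan-2-yl)-1,2,3,3a,4,5,8,8a-octahydroazulen-1-yl (2Z)-2-methylbut-2-enoate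
Conditions: pyridinium p-toluenesulfonate (cat.), acetone/H2O 10:1, 40 °C
Reagents that add atoms: water, O
Why: Mild acid-catalysed ketal hydrolysis frees the C4 ketone; the now epimerisable ring fusion should stay cis (C4 carbonyl syn to and hydrogen-bonded with the C3 hydroxyl, anti to isopropyl), and the angelate, tertiary alcohol and β,γ-alkene tolerate these conditions.

Step 13
Reactants: 21 (1S,3S,3aS,8aR)-3-hydroxy-6,8a-dimethyl-4-oxo-3-(propan-2-yl)-1,2,3,3a,4,5,8,8a-octahydroazulen-1-yl (2Z)-2-methylbut-2-enoate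
Product: 22 (1S,3S,3aR,4R,8aR)-3,4-dihydroxy-6,8a-dimethyl-3-(propan-2-yl)-1,2,3,3a,4,5,8,8a-octahydroazulen-1-yl (2Z)-2-methylbut-2-enoate
Conditions: Me4NBH(OAc)3, MeCN/AcOH 1:1, −30 °C
Reagents that add atoms: none
Why: Evans–Saksena directed reduction, in which the reagent exchanges an acetate for the C3 hydroxyl and delivers hydride intramolecularly to the concave face of the C4 carbonyl, giving the 1,3-anti diol and hence the 4R alcohol.

Step 14
Reactants: 22 (1S,3S,3aR,4R,8aR)-3,4-dihydroxy-6,8a-dimethyl-3-(propan-2-yl)-1,2,3,3a,4,5,8,8a-octahydroazulen-1-yl (2Z)-2-methylbut-2-enoate; 23 3,4,5-trimethoxybenzoyl chloride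
Product: 24 (1S,3S,3aR,4R,8aR)-3-hydroxy-6,8a-dimethyl-1-{[(2Z)-2-methylbut-2-enoyl]oxy}-3-(propan-2-yl)-1,2,3,3a,4,5,8,8a-octahydroazulen-4-yl 3,4,5-trimethoxybenzoate (target)
Conditions: pyridine, 4-(dimethylamino)pyridine (cat.), CH2Cl2, 0 to 23 °C
Reagents that add atoms: none
Why: Nucleophile-catalysed acylation (acyl chloride, pyridine/DMAP) of the only secondary hydroxyl, the tertiary carbinol being unreactive, so the product is the target.

**Compound list**

1 | (2-methoxy-4-methylphenyl)boronic acid | COc1cc(C)ccc1B(O)O | starting material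
2 | ethyl (2E)-4-methylpent-2-enoate | CCOC(=O)/C=C/C(C)C | starting material
3 | ethyl (3S)-3-(2-methoxy-4-methylphenyl)-4-methylpentanoate | CCOC(=O)C[C@@H](C(C)C)c1ccc(C)cc1OC | intermediate
4 | (3S)-3-(2-methoxy-4-methylphenyl)-4-methylpentanoic acid | OC(=O)C[C@@H](C(C)C)c1ccc(C)cc1OC | intermediate
5 | (3S)-3-(2-methoxy-4-methylphenyl)-4-methylpentanoyl chloride | ClC(=O)C[C@@H](C(C)C)c1ccc(C)cc1OC | intermediate
6 | (5S)-2-diazo-5-(2-methoxy-4-methylphenyl)-6-methylheptan-3-one | CC(=[N+]=[N-])C(=O)C[C@@H](C(C)C)c1ccc(C)cc1OC | intermediate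
7 | norcaradiene valence isomer of 8 (additional C3a–C8 bond, cyclopropane C3a–C8–C8a, diene C4=C5/C6=C7, angular methyl trans to isopropyl) | O=C1C[C@@H](C(C)C)[C@@]23C(OC)=CC(C)=C[C@@H]2[C@@]13C | intermediate
8 | (3S,8aR)-4-methoxy-6,8a-dimethyl-3-(propan-2-yl)-3,8a-dihydroazulen-1(2H)-one | O=C1C[C@@H](C(C)C)C2=C(OC)C=C(C)C=C[C@@]12C | intermediate
9 | (3S,3aR,8aR)-6,8a-dimethyl-3-(propan-2-yl)-2,3,3a,8a-tetrahydroazulene-1,4-dione (cis-fused) | O=C1C[C@@H](C(C)C)[C@H]2C(=O)C=C(C)C=C[C@@]12C | intermediate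
10 | lithium C4-dienolate of 11 (O–C4=C5, C6=C7; stereocentres as in 9) | O=C1C[C@@H](C(C)C)[C@H]2C([O-])=CC(C)=CC[C@@]12C.[Li+] | intermediate
11 | (3S,3aR,8aR)-6,8a-dimethyl-3-(propan-2-yl)-2,3,3a,5,8,8a-hexahydroazulene-1,4-dione | O=C1C[C@@H](C(C)C)[C@H]2C(=O)CC(C)=CC[C@@]12C | intermediate
12 | (3S,3aR,8aR)-4,4-(ethane-1,2-diyldioxy)-6,8a-dimethyl-3-(propan-2-yl)-2,3,3a,4,5,8-hexahydroazulen-1(8aH)-one | O=C1C[C@@H](C(C)C)[C@H]2C3(OCCO3)CC(C)=CC[C@@]12C | intermediate
13 | lithium C1(2)-enolate of 12 (O–C1=C2; stereocentres as in 12) | [Li+].[O-]C1=C[C@@H](C(C)C)[C@H]2C3(OCCO3)CC(C)=CC[C@@]12C | intermediate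
14 | (3aR,8aR)-4,4-(ethane-1,2-diyldioxy)-6,8a-dimethyl-3-(propan-2-yl)-3a,4,5,8-tetrahydroazulen-1(8aH)-one | O=C1C=C(C(C)C)[C@H]2C3(OCCO3)CC(C)=CC[C@@]12C | intermediate
15 | (1S,3aR,8aR)-4,4-(ethane-1,2-diyldioxy)-6,8a-dimethyl-3-(propan-2-yl)-1,3a,4,5,8,8a-hexahydroazulen-1-ol | O[C@H]1C=C(C(C)C)[C@H]2C3(OCCO3)CC(C)=CC[C@@]12C | intermediate
16 | (1R,2R,3S,3aS,8aR)-2,3-epoxy-4,4-(ethane-1,2-diyldioxy)-6,8a-dimethyl-3-(propan-2-yl)-1,2,3,3a,4,5,8,8a-octahydroazulen-1-ol (epoxide cis to 1-OH, trans to 8a-methyl) | O[C@H]1[C@H]3O[C@@]3(C(C)C)[C@H]2C4(OCCO4)CC(C)=CC[C@@]12C | intermediate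
17 | (1S,3S,3aS,8aR)-4,4-(ethane-1,2-diyldioxy)-6,8a-dimethyl-3-(propan-2-yl)-1,2,3,3a,4,5,8,8a-octahydroazulene-1,3-diol | O[C@H]1C[C@](O)(C(C)C)[C@H]2C3(OCCO3)CC(C)=CC[C@@]12C | intermediate
18 | (2Z)-2-methylbut-2-enoic anhydride (angelic anhydride) | C/C=C(/C)C(=O)OC(=O)/C(C)=C\C | starting material
19 | lithium 1-alkoxide of diol 17 | [Li+].[O-][C@H]1C[C@](O)(C(C)C)[C@H]2C3(OCCO3)CC(C)=CC[C@@]12C | intermediate
20 | (1S,3S,3aS,8aR)-4,4-(ethane-1,2-diyldioxy)-3-hydroxy-6,8a-dimethyl-3-(propan-2-yl)-1,2,3,3a,4,5,8,8a-octahydroazulen-1-yl (2Z)-2-methylbut-2-enoate | C/C=C(/C)C(=O)O[C@H]1C[C@](O)(C(C)C)[C@H]2C3(OCCO3)CC(C)=CC[C@@]12C | intermediate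
21 | (1S,3S,3aS,8aR)-3-hydroxy-6,8a-dimethyl-4-oxo-3-(propan-2-yl)-1,2,3,3a,4,5,8,8a-octahydroazulen-1-yl (2Z)-2-methylbut-2-enoate | C/C=C(/C)C(=O)O[C@H]1C[C@](O)(C(C)C)[C@H]2C(=O)CC(C)=CC[C@@]12C | intermediate
22 | (1S,3S,3aR,4R,8aR)-3,4-dihydroxy-6,8a-dimethyl-3-(propan-2-yl)-1,2,3,3a,4,5,8,8a-octahydroazulen-1-yl (2Z)-2-methylbut-2-enoate | C/C=C(/C)C(=O)O[C@H]1C[C@](O)(C(C)C)[C@H]2[C@H](O)CC(C)=CC[C@@]12C | intermediate
23 | 3,4,5-trimethoxybenzoyl chloride | COc1cc(C(=O)Cl)cc(OC)c1OC | starting material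
24 | (1S,3S,3aR,4R,8aR)-3-hydroxy-6,8a-dimethyl-1-{[(2Z)-2-methylbut-2-enoyl]oxy}-3-(propan-2-yl)-1,2,3,3a,4,5,8,8a-octahydroazulen-4-yl 3,4,5-trimethoxybenzoate | C/C=C(/C)C(=O)O[C@H]1C[C@](O)(C(C)C)[C@H]2[C@H](OC(=O)c3cc(OC)c(OC)c(OC)c3)CC(C)=CC[C@@]12C | target

**Step count and risks**

Total step count: 14. Longest linear sequence: 14 steps (from 1 and 2; the route is fully linear).

Most likely to fail:

Step 4 (key step). The α-methyl carbene can undergo a 1,2-hydride shift to an enone, the electron-rich arene can give aromatic substitution (tetralone) instead of ring expansion, and facial control may be incomplete. Fallback, setting out from acid chloride 5 and returning at 8: excess CH2N2 converts 5 into the terminal diazoketone (4S)-1-diazo-4-(2-methoxy-4-methylphenyl)-5-methylhexan-2-one F1, which cannot suffer the hydride shift. Rh2(OAc)4 takes it through the des-methyl norcaradiene F2 to (3S,8aR)-4-methoxy-6-methyl-3-(propan-2-yl)-3,8a-dihydroazulen-1(2H)-one F3. The angular methyl is then introduced by C-alkylation of the extended potassium enolate of F3 (KOt-Bu, MeI, THF, −78 °C), MeI entering anti to the isopropyl group. This gives methoxyazulenone 8, which is hydrolysed to 9 as in step 4.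

Step 5. Over-reduction of the C1 ketone, or γ-protonation of the dienolate, would give the alcohol or the conjugated enone. Fallback, setting out from 9 and returning at 12: hydrogenation with RhCl(PPh3)3 (H2, 1 atm, benzene) saturates only the disubstituted C7=C8 alkene and gives the conjugated enone (3S,3aR,8aR)-6,8a-dimethyl-3-(propan-2-yl)-2,3,3a,7,8,8a-hexahydroazulene-1,4-dione F4. Deconjugative ketalisation of F4 (ethylene glycol, p-toluenesulfonic acid, benzene, Dean–Stark) moves the alkene to C6=C7 while forming the dioxolane, landing directly on 12.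

Step 11. The secondary hydroxyl is next to a quaternary carbon, and angelates isomerise easily to tiglates. Fallback, setting out from diol 17 and returning at 20: O1 is esterified with 2-[bis(2,2,2-trifluoroethoxy)phosphoryl]propanoic acid (EDC·HCl, DMAP, CH2Cl2) to give (1S,3S,3aS,8aR)-4,4-(ethane-1,2-diyldioxy)-3-hydroxy-6,8a-dimethyl-3-(propan-2-yl)-1,2,3,3a,4,5,8,8a-octahydroazulen-1-yl 2-[bis(2,2,2-trifluoroethoxy)phosphoryl]propanoate F5. A Still–Gennari olefination with acetaldehyde (KN(SiMe3)2, 18-crown-6, THF, −78 °C) then builds the (Z)-2-methylbut-2-enoate on the molecule, giving 20.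

**Further compounds**

F1 | step 4 | (4S)-1-diazo-4-(2-methoxy-4-methylphenyl)-5-methylhexan-2-one | [N-]=[N+]=CC(=O)C[C@@H](C(C)C)c1ccc(C)cc1OC
F2 | step 4 | des-methyl norcaradiene (valence isomer of F3 with cyclopropane C3a–C8–C8a) | O=C1C[C@@H](C(C)C)[C@@]23C(OC)=CC(C)=C[C@@H]2[C@@H]13
F3 | step 4 | (3S,8aR)-4-methoxy-6-methyl-3-(propan-2-yl)-3,8a-dihydroazulen-1(2H)-one | O=C1C[C@@H](C(C)C)C2=C(OC)C=C(C)C=C[C@@H]12
F4 | step 5 | (3S,3aR,8aR)-6,8a-dimethyl-3-(propan-2-yl)-2,3,3a,7,8,8a-hexahydroazulene-1,4-dione | O=C1C[C@@H](C(C)C)[C@H]2C(=O)C=C(C)CC[C@@]12C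
F5 | step 11 | (1S,3S,3aS,8aR)-4,4-(ethane-1,2-diyldioxy)-3-hydroxy-6,8a-dimethyl-3-(propan-2-yl)-1,2,3,3a,4,5,8,8a-octahydroazulen-1-yl 2-[bis(2,2,2-trifluoroethoxy)phosphoryl]propanoate | CC(C(=O)O[C@H]1C[C@](O)(C(C)C)[C@H]2C3(OCCO3)CC(C)=CC[C@@]12C)P(=O)(OCC(F)(F)F)OCC(F)(F)F
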